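## The problem

The target 26 is a 2H-chromene: a benzene ring (ring A) fused across C4a–C8a to a pyran ring (ring B) that holds the C3=C4 double bond. C2 carries a methyl group and a CH2O–acyl arm whose acyl group is (E)-feruloyl; C6 carries an acetyl group and C7 a free hydroxyl.

The only stereocentre is C2, a fully substituted ether carbon of R configuration. Nothing else in the molecule can relay or repair it, so it must be brought in once and then kept away from every process that breaks the O1–C2 bond. Two such processes are real: a 2H-chromene can open to an ortho-quinone methide by retro-6π electrocyclisation on heating or in light and reclose to either enantiomer, and strong acid can ionise the tertiary ether.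

The fragile groups are the cinnamate ester (base, nucleophiles, light), the guaiacol phenol, the chromene double bond (acid, hydrogenation, oxidants) and the ortho-hydroxyaryl ketone. The C7 hydroxyl of that ketone is hydrogen-bonded to the C6 carbonyl and is therefore a poor acyl acceptor.

Ring A is oxygenated as a resorcinol (O1 on C8a, hydrogen on C8, hydroxyl on C7), which is exactly the pattern produced when a vinylketene joins an alkoxyalkyne. Because O1 is tied back to C4a through C2, C3 and C4, the alkyne oxygen can be the pyran oxygen, and one cascade could close ring B and build ring A from an open chain. The acetyl group sits ortho to the C7 hydroxyl and para to O1, the site at which a 7-hydroxychroman is acylated anyway, so it can be added after the rings exist.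

## Retrosynthesis

**Ester C–O bond.** The first cut is the acyl–oxygen bond of the ester, dividing 26 into the chromene diol 22 and a ferulic acid unit. Attaching the cinnamate last keeps the most base- and light-sensitive group away from organometallics, irradiation and DDQ. The acid is used as its 4-O-acetate 24 (one step from ferulic acid 23), so the last intermediate is acetate 25 and the final operation a mild deacetylation. The esterification must choose the primary hydroxyl of 22 over the C7 phenol; the hydrogen bond of that phenol to the C6 acetyl is relied on for this.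

**C3=C4 double bond.** Removing the alkene leads from 22 through the chromene acetate 21 to the chroman acetate 20. A chroman cannot open electrocyclically, so all earlier chemistry is done at that level and the alkene appears only three steps from the end. The forward step needs hydride abstraction at C4, which the para C7 hydroxyl assists. It also needs the primary hydroxyl masked so that it cannot add to the C4 cation; the acetate left there by the preceding acylation serves.

**C6–acetyl bond.** A Friedel–Crafts disconnection gives the diol 19. Carrying the acetyl through the ring-forming cascade would need a substituted vinyl ketone and a second enolisable ketone during diazo transfer. Acylation afterwards is simpler, because C6 is the electronically and sterically preferred position. The forward reaction must acylate C6 and not C8.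

**Benzyl ether.** 19 is the debenzylated form of chromanol 18. A benzyl ether is chosen for the C2 arm because it cannot migrate to the neighbouring tertiary alkoxide and withstands KH and butyllithium. It leaves by hydrogenolysis at a stage where the molecule has no alkene or ketone.

**Both rings (key disconnection).** Cutting C4a–C8a, C7–C8 and C6–C7 of 18 leads back through dienylketene 17, cyclobutenone 16 and vinylketene 15 to the acyclic diazo enone 14. In 14, C8a and C8 are the two carbons of an ethynyl ether on the C2 oxygen, C7 is the ketone carbon, C4a the diazo carbon and C5–C6 the vinyl group. The neighbouring cuts at O1–C8a or O1–C2 start from a bought arene. This one makes both rings in one operation and derives the 1,3-dioxygenation, the free C8 and the open C6 from connectivity alone. The precursor has no ring and one stereocentre. The forward reaction asks that the ketene add to its own ynol ether faster than it dimerises, and that cyclobutenone opening and 6π closure follow; this intramolecular form is untested.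

**Diazo group and enone.** The C=N2 unit of 14 is traced to vinyl ketone 12 by diazo transfer through the trifluoroacetyl derivative 13, the method of choice for enones. 12 comes from aldehyde 9 and vinylmagnesium bromide 10 by addition (alcohol 11) and oxidation, and 9 from silyl ether 7 via alcohol 8. Every reagent here must be non-acidic and used cold, since the tertiary ethynyl ether is present throughout.

**Ynol ether O–C(sp) bond.** 7 arises from tertiary alcohol 4 and trichloroethylene 5 through dichlorovinyl ether 6. The second stage uses butyllithium, so this bond must be made before any carbonyl exists. That is why the future ketone carbon is still a silyl-protected primary alcohol in 4.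

**Chain C–C bond and the stereocentre.** Cutting the C3–C4 bond of the hexane chain of 4 gives epoxide 2 and the three-carbon bromide 3 (used as its Grignard reagent). 2 is the benzyl ether of (S)-2-methylglycidol 1. Opening at the CH2 terminus leaves the tertiary C–O bond untouched, so the stereocentre of 26 is bought with 1.

## Roads not taken

Alternative 1: The cut is O1–C8a. Base converts the tertiary hydroxyl of the (Z)-styrenyl carbinol A2 into its alkoxide, which displaces the fluoride para to the acetyl group and closes chromene A1 in one step.
- Merits: ring A is bought fully substituted, the C3=C4 bond and acetyl group are already in place, and intramolecular SNAr onto a para-acyl fluoroarene is a known reaction class.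
- Weak points: A2 needs a Z alkene (semi-hydrogenation of an aryl alkyne) and an enantioenriched tertiary propargylic carbinol in which methyl and a protected hydroxymethyl group must be told apart. The nucleophile is a hindered tertiary allylic alkoxide made with strong base beside an enolisable methyl ketone. A1 must still lose an acetal under acid and a 4-methoxybenzyl group, both on the acid-sensitive chromene.
- Comparison: on step count and precedent this road is better than the chosen one. The chosen plan sets against it a stereocentre that comes complete from a chiral-pool epoxide, ring A oxygens that never carry protecting groups, and an alkene that appears only at the end, so C2 is not exposed as a chromene for half the synthesis.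

Alternative 2: The cut is O1–C2. Pd2(dba)3 (zerovalent palladium) with a chiral diphosphine ionises the allylic carbonate A4, and the phenol para to the acetyl group attacks the more substituted end of the π-allyl complex to give the 2-methyl-2-vinylchroman A3. The other phenol is held by the acetyl group and cannot reach.
- Merits: catalytic, enantioselective construction of C2, a bought arene with the acetyl in place, and close precedent for quaternary chroman centres.
- Weak points: the vinyl group is one carbon too long. It must be cleaved oxidatively and reduced to CH2OH beside an electron-rich phenol and an aryl ketone that hydride would also reduce, which brings protecting groups back. Enantiomeric purity depends on the ligand and on the geometric purity of A4 and is not assured at a fully substituted carbon. The C3–C4 dehydrogenation remains, as in the chosen plan.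
- Comparison: A3 is reached in fewer steps than 20, and there this road is ahead. The chosen plan offers in return an enantiopure C2 with the correct carbon count and oxidation level on its arm from the start.

Alternative 3: The cuts are C2–C3 and O1–C2 (Kabbe condensation). A chiral amine condenses one acetyl methyl of the symmetric diketone A6 with the carbonyl of the silyloxy ketone A7, and the neighbouring phenol adds to the resulting enone to give chromanone A5.
- Merits: this is the shortest road. Either acetyl of A6 gives the same product, the second one is the C6 acetyl of the target, and the C4 carbonyl lets the double bond be made by reduction and dehydration without DDQ.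
- Weak points: the oxa-Michael closure must distinguish methyl from silyloxymethyl at a ketone-derived carbon, it is reversible under the amine conditions, and enantioselective versions at fully substituted centres are few. The C4 ketone must also be reduced beside the C6 acetyl.
- Comparison: if the selectivity could be secured, A5 would give the most economical synthesis, clearly shorter than the chosen one. The chosen plan sets a secure absolute configuration against that economy and accepts more steps for it.

Key step: step 9

Remark: (S)-2-methylglycidol 1 is taken as a purchasable chiral-pool epoxide; ring atoms keep their chromene numbers (O1, C2, C3, C4, C4a, C5 to C8, C8a) in acyclic precursors too, and the carbinol carbon of 11 and the ring-fusion carbon of transient 16 form as epimer mixtures and are left open in their SMILES.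

## Route

Step 1
Reactants: 1 (S)-2-methylglycidol
Product: 2 (R)-2-[(benzyloxy)methyl]-2-methyloxirane
Conditions: NaH, BnBr, Bu4NI (cat.), THF, 0 °C → rt
Reagents that add atoms: benzyl bromide, BrCc1ccccc1
Why: Williamson etherification of the primary alkoxide; the quaternary carbon is untouched, and the Payne rearrangement of this alkoxide is degenerate and returns the same enantiomer, so the centre is carried over unchanged (the descriptor becomes R only through the priority rules).

Step 2
Reactants: 2 (R)-2-[(benzyloxy)methyl]-2-methyloxirane; 3 (3-bromopropoxy)(tert-butyl)dimethylsilane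
Product: 4 (2R)-1-(benzyloxy)-6-[(tert-butyldimethylsilyl)oxy]-2-methylhexan-2-ol
Conditions: Mg, THF (Grignard reagent from 3); CuI (10 mol%), −30 → 0 °C
Reagents that add atoms: none
Why: Copper-catalysed Grignard opening of a 2,2-disubstituted epoxide proceeds by SN2 attack at the CH2 terminus, so the tertiary C–O bond and the configuration of the future C2 are retained; the silyl ether masks the carbon that will become the ketone.

Step 3
Reactants: 4 (2R)-1-(benzyloxy)-6-[(tert-butyldimethylsilyl)oxy]-2-methylhexan-2-ol; 5 trichloroethylene
Product: 7 (2R)-1-(benzyloxy)-6-[(tert-butyldimethylsilyl)oxy]-2-(ethynyloxy)-2-methylhexane, via dichlorovinyl ether 6 (not isolated)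
Conditions: KH, THF, 0 °C; Cl2C=CHCl, −50 °C → rt; n-BuLi, −78 → −40 °C; MeOH
Reagents that add atoms: none
Why: Trichloroethylene route to alkoxyacetylenes: the potassium alkoxide adds to dichloroacetylene formed in situ to give 6, and n-BuLi then effects elimination and chlorine–lithium exchange to the lithium alkynyl ether, which MeOH protonates. Tertiary alkoxides are competent in this addition and the benzyl ether cannot migrate to the alkoxide; from here on everything is kept at or below room temperature and free of acid, because a tertiary ethynyl ether is prone to retro-ene loss of ketene and to hydration.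

Step 4
Reactants: 7 (2R)-1-(benzyloxy)-6-[(tert-butyldimethylsilyl)oxy]-2-(ethynyloxy)-2-methylhexane
Product: 8 (5R)-6-(benzyloxy)-5-(ethynyloxy)-5-methylhexan-1-ol
Conditions: Bu4NF, THF, 0 °C → rt
Reagents that add atoms: none
Why: Fluoride cleavage of the primary silyl ether; ynol ethers tolerate basic fluoride and the benzyl ether is orthogonal.

Step 5
Reactants: 8 (5R)-6-(benzyloxy)-5-(ethynyloxy)-5-methylhexan-1-ol
Product: 9 (5R)-6-(benzyloxy)-5-(ethynyloxy)-5-methylhexanal
Conditions: SO3·pyridine, DMSO, i-Pr2NEt, CH2Cl2, 0 °C
Reagents that add atoms: none
Why: Parikh–Doering oxidation of the primary alcohol runs amine-buffered at 0 °C, with no acid or carboxylic acid present that could add to the ynol ether.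

Step 6
Reactants: 9 (5R)-6-(benzyloxy)-5-(ethynyloxy)-5-methylhexanal; 10 vinylmagnesium bromide
Product: 11 (3RS,7R)-8-(benzyloxy)-7-(ethynyloxy)-7-methyloct-1-en-3-ol
Conditions: CH2=CHMgBr, THF, −78 → −20 °C; aq. NH4Cl, 0 °C
Reagents that add atoms: none
Why: Grignard 1,2-addition to the aldehyde; the new carbinol centre forms without control, which is immaterial because it is oxidised in the next step (a second equivalent of reagent covers deprotonation of the alkyne C–H).

Step 7
Reactants: 11 (3RS,7R)-8-(benzyloxy)-7-(ethynyloxy)-7-methyloct-1-en-3-ol
Product: 12 (7R)-8-(benzyloxy)-7-(ethynyloxy)-7-methyloct-1-en-3-one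
Conditions: MnO2, CH2Cl2, rt
Reagents that add atoms: none
Why: MnO2 oxidation of an allylic alcohol to the enone is neutral and heterogeneous, so the vinyl ketone and the ynol ether are obtained by filtration without exposure to acid or base.

Step 8
Reactants: 12 (7R)-8-(benzyloxy)-7-(ethynyloxy)-7-methyloct-1-en-3-one
Product: 14 (7R)-8-(benzyloxy)-4-diazo-7-(ethynyloxy)-7-methyloct-1-en-3-one, via trifluoroacetyl enone 13 (not isolated)
Conditions: LiN(SiMe3)2, THF, −78 °C; CF3CO2CH2CF3; then MsN3, Et3N, H2O, MeCN, rt
Reagents that add atoms: methanesulfonyl azide, CS(=O)(=O)N=[N+]=[N-]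
Why: Detrifluoroacetylative diazo transfer, the established way to α′-diazo enones: kinetic enolisation on the alkyl side (the only enolisable position) and trifluoroacetylation activate C4 for diazo transfer, after which the trifluoroacetyl group is cleaved. The ketone is far more acidic than the alkyne C–H and is deprotonated selectively; inverse addition at −78 °C limits Michael oligomerisation of the vinyl ketone.

Step 9
Reactants: 14 (7R)-8-(benzyloxy)-4-diazo-7-(ethynyloxy)-7-methyloct-1-en-3-one
Product: 18 (2R)-2-[(benzyloxy)methyl]-2-methyl-3,4-dihydro-2H-chromen-7-ol, via vinylketene 15 (not isolated), via cyclobutenone 16 (not isolated), via dienylketene 17 (not isolated)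
Conditions: hν (300 nm), degassed ClCH2CH2Cl (0.005 M), 20 °C; then 80 °C, dark
Reagents that add atoms: none
Why: Proposed new method: light expels N2 from 14 and the vinyl group migrates to the carbene carbon (photochemical Wolff rearrangement) to give vinylketene 15; the closest known reaction is the intermolecular photochemical benzannulation of α′-diazo enones with alkoxyalkynes (the diazo ketone variant of the Danheiser benzannulation), which has not been run with the alkyne tethered through its oxygen. The ketene then adds [2+2] to the ynol ether, its carbonyl carbon bonding to the nucleophilic terminal alkyne carbon (C7–C8) and its substituted carbon to the oxygen-bearing carbon (C4a–C8a); this closes ring B as a six-membered ring in the fused mode of an intramolecular ketene cycloaddition and gives cyclobutenone 16. 16 opens by 4π electrocyclic ring-opening (thermal or photochemical) to dienylketene 17, in which ketene and vinyl group are held cis on the ring double bond, and 6π electrocyclisation (C6–C7) followed by tautomerisation closes ring A as the phenol. No lasting stereocentre is created: the ring-fusion carbon of 16 forms as either epimer and becomes sp2 again on ring-opening, and C2 is a spectator. The regiochemistry is fixed twice, by the polarisation of the ynol ether and by the four-atom tether C4–C3–C2–O1, which allows only this orientation. What is not guaranteed is that the intramolecular [2+2] outruns ketene dimerisation, carbene 1,2-hydrogen shift and dipolar addition of the diazo group; high dilution, the nucleophilicity of the ynol ether, the gem-disubstituted C2 in the tether and irradiation at 20 °C are meant to secure it. Heating to 80 °C is applied only after the diazo ketone and the thermally labile ynol ether are consumed, to drive residual 16 through to 18.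

Step 10
Reactants: 18 (2R)-2-[(benzyloxy)methyl]-2-methyl-3,4-dihydro-2H-chromen-7-ol
Product: 19 (2R)-2-(hydroxymethyl)-2-methyl-3,4-dihydro-2H-chromen-7-ol
Conditions: H2 (1 atm), 10% Pd/C, EtOAc, rt
Reagents that add atoms: none
Why: Hydrogenolysis of the aliphatic benzyl ether; at this stage the molecule has no alkene or ketone, so nothing else is reducible and C2 is untouched.

Step 11
Reactants: 19 (2R)-2-(hydroxymethyl)-2-methyl-3,4-dihydro-2H-chromen-7-ol
Product: 20 [(2R)-6-acetyl-7-hydroxy-2-methyl-3,4-dihydro-2H-chromen-2-yl]methyl acetate
Conditions: AcOH, BF3·OEt2, 80 °C; aq. NaOAc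
Reagents that add atoms: acetic acid, CC(=O)O
Why: Friedel–Crafts acylation with the AcOH–BF3 complex, the standard entry to 6-acetyl-7-hydroxychromans: attack occurs at C6, ortho to the hydroxyl and para to O1, not at the hindered C8 between two oxygens, and the product is shielded from a second acylation as its boron chelate until work-up. The same medium esterifies the primary alcohol, which is wanted as protection for the next step; the tertiary ether at C2 is deactivated toward ionisation by the adjacent acyloxymethyl group, and 2,2-dialkylchromans are known to survive these conditions.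

Step 12
Reactants: 20 [(2R)-6-acetyl-7-hydroxy-2-methyl-3,4-dihydro-2H-chromen-2-yl]methyl acetate
Product: 22 1-[(2R)-7-hydroxy-2-(hydroxymethyl)-2-methyl-2H-chromen-6-yl]ethan-1-one, via chromene acetate 21 (not isolated)
Conditions: DDQ, 1,4-dioxane, 40 °C, dark; filter; then K2CO3 (cat.), MeOH, 0 °C → rt
Reagents that add atoms: none
Why: DDQ dehydrogenation of a chroman to the 2H-chromene: hydride abstraction from C4 is assisted by the para C7 hydroxyl and is followed by loss of the C3 proton, while the acetate keeps the primary hydroxyl from capturing the C4 cation. Mild temperature and darkness avoid reversible electrocyclic opening of the chromene, which would erode C2; base-catalysed methanolysis in the same flask then frees the primary alcohol.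

Step 13
Reactants: 23 ferulic acid
Product: 24 (E)-3-(4-acetoxy-3-methoxyphenyl)prop-2-enoic acid
Conditions: Ac2O, pyridine, rt; then H2O
Reagents that add atoms: acetic anhydride, CC(=O)OC(C)=O
Why: Acetylation of the phenol; the mixed anhydride formed at the carboxyl group is hydrolysed on aqueous work-up, leaving the (E)-acid with the phenol masked.

Step 14
Reactants: 22 1-[(2R)-7-hydroxy-2-(hydroxymethyl)-2-methyl-2H-chromen-6-yl]ethan-1-one; 24 (E)-3-(4-acetoxy-3-methoxyphenyl)prop-2-enoic acid
Product: 25 [(2R)-6-acetyl-7-hydroxy-2-methyl-2H-chromen-2-yl]methyl (E)-3-(4-acetoxy-3-methoxyphenyl)prop-2-enoate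
Conditions: EDC·HCl, DMAP (cat.), CH2Cl2, 0 °C → rt, dark
Reagents that add atoms: none
Why: Steglich esterification; the primary alcohol is acylated in preference to the C7 hydroxyl, which is deactivated by its hydrogen bond to the C6 acetyl, and any aryl ester formed there would be cleaved in the last step.

Step 15
Reactants: 25 [(2R)-6-acetyl-7-hydroxy-2-methyl-2H-chromen-2-yl]methyl (E)-3-(4-acetoxy-3-methoxyphenyl)prop-2-enoate
Product: 26 [(2R)-6-acetyl-7-hydroxy-2-methyl-2H-chromen-2-yl]methyl (E)-3-(4-hydroxy-3-methoxyphenyl)prop-2-enoate
Conditions: K2CO3 (cat.), MeOH, 0 °C, dark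
Reagents that add atoms: none
Why: Base-catalysed methanolysis cleaves the aryl acetate within minutes at 0 °C, while the hindered alkyl cinnamate, the chromene and the (E)-alkene are left alone; C2 is not involved.

## Compound list

1 | (S)-2-methylglycidol | OC[C@@]1(C)CO1 | starting material
2 | (R)-2-[(benzyloxy)methyl]-2-methyloxirane | c1ccccc1COC[C@@]1(C)CO1 | intermediate
3 | (3-bromopropoxy)(tert-butyl)dimethylsilane | BrCCCO[Si](C)(C)C(C)(C)C | starting material
4 | (2R)-1-(benzyloxy)-6-[(tert-butyldimethylsilyl)oxy]-2-methylhexan-2-ol | c1ccccc1COC[C@@](O)(C)CCCCO[Si](C)(C)C(C)(C)C | intermediate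
5 | trichloroethylene | ClC=C(Cl)Cl | starting material
6 | (2R)-1-(benzyloxy)-6-[(tert-butyldimethylsilyl)oxy]-2-{[(E)-1,2-dichloroethenyl]oxy}-2-methylhexane | c1ccccc1COC[C@@](O/C(Cl)=C\Cl)(C)CCCCO[Si](C)(C)C(C)(C)C | intermediate
7 | (2R)-1-(benzyloxy)-6-[(tert-butyldimethylsilyl)oxy]-2-(ethynyloxy)-2-methylhexane | c1ccccc1COC[C@@](OC#C)(C)CCCCO[Si](C)(C)C(C)(C)C | intermediate
8 | (5R)-6-(benzyloxy)-5-(ethynyloxy)-5-methylhexan-1-ol | c1ccccc1COC[C@@](OC#C)(C)CCCCO | intermediate
9 | (5R)-6-(benzyloxy)-5-(ethynyloxy)-5-methylhexanal | c1ccccc1COC[C@@](OC#C)(C)CCCC=O | intermediate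
10 | vinylmagnesium bromide | C=C[Mg]Br | starting material
11 | (3RS,7R)-8-(benzyloxy)-7-(ethynyloxy)-7-methyloct-1-en-3-ol (both C3 epimers) | c1ccccc1COC[C@@](OC#C)(C)CCCC(O)C=C | intermediate
12 | (7R)-8-(benzyloxy)-7-(ethynyloxy)-7-methyloct-1-en-3-one | c1ccccc1COC[C@@](OC#C)(C)CCCC(=O)C=C | intermediate
13 | (7R)-8-(benzyloxy)-7-(ethynyloxy)-7-methyl-4-(trifluoroacetyl)oct-1-en-3-one, drawn as its chelated enol | c1ccccc1COC[C@@](OC#C)(C)CC/C(C(=O)C=C)=C(/O)C(F)(F)F | intermediate
14 | (7R)-8-(benzyloxy)-4-diazo-7-(ethynyloxy)-7-methyloct-1-en-3-one | c1ccccc1COC[C@@](OC#C)(C)CCC(=[N+]=[N-])C(=O)C=C | intermediate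
15 | (5R)-6-(benzyloxy)-2-ethenyl-5-(ethynyloxy)-5-methylhex-1-en-1-one (vinylketene) | c1ccccc1COC[C@@](OC#C)(C)CCC(C=C)=C=O | intermediate
16 | (3R)-3-[(benzyloxy)methyl]-6-ethenyl-3-methyl-2-oxabicyclo[4.2.0]oct-1(8)-en-7-one (both C6 epimers) | c1ccccc1COC[C@@]1(C)CCC2(C=C)C(=O)C=C2O1 | intermediate
17 | 2-[(2R)-2-[(benzyloxy)methyl]-5-ethenyl-2-methyl-3,4-dihydro-2H-pyran-6-yl]ethen-1-one (dienylketene) | c1ccccc1COC[C@@]1(C)CCC(C=C)=C(C=C=O)O1 | intermediate
18 | (2R)-2-[(benzyloxy)methyl]-2-methyl-3,4-dihydro-2H-chromen-7-ol | c1ccccc1COC[C@@]1(C)CCc2ccc(O)cc2O1 | intermediate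
19 | (2R)-2-(hydroxymethyl)-2-methyl-3,4-dihydro-2H-chromen-7-ol | OC[C@@]1(C)CCc2ccc(O)cc2O1 | intermediate
20 | [(2R)-6-acetyl-7-hydroxy-2-methyl-3,4-dihydro-2H-chromen-2-yl]methyl acetate | CC(=O)OC[C@@]1(C)CCc2cc(C(C)=O)c(O)cc2O1 | intermediate
21 | [(2R)-6-acetyl-7-hydroxy-2-methyl-2H-chromen-2-yl]methyl acetate | CC(=O)OC[C@@]1(C)C=Cc2cc(C(C)=O)c(O)cc2O1 | intermediate
22 | 1-[(2R)-7-hydroxy-2-(hydroxymethyl)-2-methyl-2H-chromen-6-yl]ethan-1-one | OC[C@@]1(C)C=Cc2cc(C(C)=O)c(O)cc2O1 | intermediate
23 | ferulic acid | COc1cc(/C=C/C(=O)O)ccc1O | starting material
24 | (E)-3-(4-acetoxy-3-methoxyphenyl)prop-2-enoic acid | COc1cc(/C=C/C(=O)O)ccc1OC(C)=O | intermediate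
25 | [(2R)-6-acetyl-7-hydroxy-2-methyl-2H-chromen-2-yl]methyl (E)-3-(4-acetoxy-3-methoxyphenyl)prop-2-enoate | COc1cc(/C=C/C(=O)OC[C@@]2(C)C=Cc3cc(C(C)=O)c(O)cc3O2)ccc1OC(C)=O | intermediate
26 | [(2R)-6-acetyl-7-hydroxy-2-methyl-2H-chromen-2-yl]methyl (E)-3-(4-hydroxy-3-methoxyphenyl)prop-2-enoate (CNP0375196.1) | COc1cc(/C=C/C(=O)OC[C@@]2(C)C=Cc3cc(C(C)=O)c(O)cc3O2)ccc1O | target

## Step count and least certain steps

Total: 15 steps. Longest linear sequence: 14 steps (steps 1–12, 14 and 15 from 1); step 13 is a one-step side branch.

**Step 9 (key step, the one flagged as new).** The intramolecular [2+2] may be too slow, because the linear ynol ether must bend into a six-membered transition state. Ketene dimerisation, 1,2-hydrogen shift of the carbene, or loss of ketene from the ynol ether by retro-ene could then take over. The fallback uses known chemistry, sets out from epoxide 2 and returns at diol 19. Copper-catalysed opening of 2 with the benzylic Grignard reagent of 4-(benzyloxy)-2-bromobenzyl chloride should give (2R)-1-(benzyloxy)-4-[4-(benzyloxy)-2-bromophenyl]-2-methylbutan-2-ol F1. Intramolecular C–O coupling of the tertiary alcohol with the aryl bromide (Pd(OAc)2, 2-(di-tert-butylphosphino)-1,1'-binaphthyl, Cs2CO3, toluene, 80 °C) should close ring B to (2R)-7-(benzyloxy)-2-[(benzyloxy)methyl]-2-methyl-3,4-dihydro-2H-chromene F2. Hydrogenolysis of both benzyl ethers (H2, Pd/C) then gives 19.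

**Step 8.** Michael oligomerisation of the unhindered vinyl ketone may compete during enolisation. The product's diazo group may also add as a dipole to its own ynol ether or to the acryloyl unit of a second molecule on standing. The fallback sets out from aldehyde 9 and returns at chromanol 18; it replaces the vinyl group by a β-silylvinyl group, a hindered and more robust Michael acceptor.
- Addition of (E)-2-(trimethylsilyl)vinyllithium to 9 should give (1E,3RS,7R)-8-(benzyloxy)-7-(ethynyloxy)-7-methyl-1-(trimethylsilyl)oct-1-en-3-ol F3.
- MnO2 oxidation gives (1E,7R)-8-(benzyloxy)-7-(ethynyloxy)-7-methyl-1-(trimethylsilyl)oct-1-en-3-one F4.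
- Diazo transfer as in step 8 gives (1E,7R)-8-(benzyloxy)-4-diazo-7-(ethynyloxy)-7-methyl-1-(trimethylsilyl)oct-1-en-3-one F5.
- Irradiation as in step 9 should give (2R)-2-[(benzyloxy)methyl]-2-methyl-6-(trimethylsilyl)-3,4-dihydro-2H-chromen-7-ol F6, with the silyl group on C6.
- Protodesilylation (CF3CO2H, CH2Cl2, 0 °C) leads to 18.

**Step 3.** Addition of the hindered tertiary alkoxide to dichloroacetylene may be incomplete. Excess butyllithium may lithiate the benzylic position. The tertiary ethynyl ether may be lost during isolation through retro-ene fragmentation or hydration on silica. The fallback sets out from alcohol 4 and returns at 7. Formylation (acetic formic anhydride, pyridine) gives (2R)-1-(benzyloxy)-6-[(tert-butyldimethylsilyl)oxy]-2-methylhexan-2-yl formate F7. Dibromo-olefination of the formate (CBr4, PPh3) gives (2R)-1-(benzyloxy)-6-[(tert-butyldimethylsilyl)oxy]-2-[(2,2-dibromoethenyl)oxy]-2-methylhexane F8. n-BuLi at −78 °C followed by MeOH then gives 7.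

**Step 12.** If the dehydrogenation needs more heat than planned, the chromene may open and reclose electrocyclically and C2 would partly racemise; over-oxidation is the second danger. The fallback sets out from 20 and returns at 22, and forms the alkene by elimination at room temperature.
- Acetylation of the phenol (Ac2O, pyridine, DMAP) gives [(2R)-7-acetoxy-6-acetyl-2-methyl-3,4-dihydro-2H-chromen-2-yl]methyl acetate F9.
- Benzylic bromination at C4 (NBS, AIBN, PhCF3, 70 °C) gives [(2R,4RS)-7-acetoxy-6-acetyl-4-bromo-2-methyl-3,4-dihydro-2H-chromen-2-yl]methyl acetate F10.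
- Elimination with DBU (THF, 0 °C → rt, dark) gives [(2R)-7-acetoxy-6-acetyl-2-methyl-2H-chromen-2-yl]methyl acetate F11.
- Methanolysis (K2CO3, MeOH, 0 °C) gives 22.

## Further compounds

F1 | step 9 | (2R)-1-(benzyloxy)-4-[4-(benzyloxy)-2-bromophenyl]-2-methylbutan-2-ol | c1ccccc1COC[C@@](O)(C)CCc1ccc(OCc2ccccc2)cc1Br
F2 | step 9 | (2R)-7-(benzyloxy)-2-[(benzyloxy)methyl]-2-methyl-3,4-dihydro-2H-chromene | c1ccccc1COC[C@@]1(C)CCc2ccc(OCc3ccccc3)cc2O1
F3 | step 8 | (1E,3RS,7R)-8-(benzyloxy)-7-(ethynyloxy)-7-methyl-1-(trimethylsilyl)oct-1-en-3-ol | c1ccccc1COC[C@@](OC#C)(C)CCCC(O)/C=C/[Si](C)(C)C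
F4 | step 8 | (1E,7R)-8-(benzyloxy)-7-(ethynyloxy)-7-methyl-1-(trimethylsilyl)oct-1-en-3-one | c1ccccc1COC[C@@](OC#C)(C)CCCC(=O)/C=C/[Si](C)(C)C
F5 | step 8 | (1E,7R)-8-(benzyloxy)-4-diazo-7-(ethynyloxy)-7-methyl-1-(trimethylsilyl)oct-1-en-3-one | c1ccccc1COC[C@@](OC#C)(C)CCC(=[N+]=[N-])C(=O)/C=C/[Si](C)(C)C
F6 | step 8 | (2R)-2-[(benzyloxy)methyl]-2-methyl-6-(trimethylsilyl)-3,4-dihydro-2H-chromen-7-ol | c1ccccc1COC[C@@]1(C)CCc2cc([Si](C)(C)C)c(O)cc2O1
F7 | step 3 | (2R)-1-(benzyloxy)-6-[(tert-butyldimethylsilyl)oxy]-2-methylhexan-2-yl formate | c1ccccc1COC[C@@](OC=O)(C)CCCCO[Si](C)(C)C(C)(C)C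
F8 | step 3 | (2R)-1-(benzyloxy)-6-[(tert-butyldimethylsilyl)oxy]-2-[(2,2-dibromoethenyl)oxy]-2-methylhexane | c1ccccc1COC[C@@](OC=C(Br)Br)(C)CCCCO[Si](C)(C)C(C)(C)C
F9 | step 12 | [(2R)-7-acetoxy-6-acetyl-2-methyl-3,4-dihydro-2H-chromen-2-yl]methyl acetate | CC(=O)OC[C@@]1(C)CCc2cc(C(C)=O)c(OC(C)=O)cc2O1
F10 | step 12 | [(2R,4RS)-7-acetoxy-6-acetyl-4-bromo-2-methyl-3,4-dihydro-2H-chromen-2-yl]methyl acetate (both C4 epimers) | CC(=O)OC[C@@]1(C)CC(Br)c2cc(C(C)=O)c(OC(C)=O)cc2O1
F11 | step 12 | [(2R)-7-acetoxy-6-acetyl-2-methyl-2H-chromen-2-yl]methyl acetate | CC(=O)OC[C@@]1(C)C=Cc2cc(C(C)=O)c(OC(C)=O)cc2O1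
A1 | alternative 1 | 1-[(2R)-7-(methoxymethoxy)-2-{[(4-methoxybenzyl)oxy]methyl}-2-methyl-2H-chromen-6-yl]ethan-1-one | COc1ccc(COC[C@@]2(C)C=Cc3cc(C(C)=O)c(OCOC)cc3O2)cc1
A2 | alternative 1 | 1-{4-fluoro-5-[(1Z,3R)-3-hydroxy-4-[(4-methoxybenzyl)oxy]-3-methylbut-1-en-1-yl]-2-(methoxymethoxy)phenyl}ethan-1-one | COc1ccc(COC[C@@](O)(C)/C=C\c2cc(C(C)=O)c(OCOC)cc2F)cc1
A3 | alternative 2 | 1-[(2R)-2-ethenyl-7-hydroxy-2-methyl-3,4-dihydro-2H-chromen-6-yl]ethan-1-one | C=C[C@@]1(C)CCc2cc(C(C)=O)c(O)cc2O1
A4 | alternative 2 | (2E)-5-(5-acetyl-2,4-dihydroxyphenyl)-3-methylpent-2-en-1-yl methyl carbonate | COC(=O)OC/C=C(\C)CCc1cc(C(C)=O)c(O)cc1O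
A5 | alternative 3 | (2R)-6-acetyl-2-{[(tert-butyldimethylsilyl)oxy]methyl}-7-hydroxy-2-methyl-2,3-dihydro-4H-chromen-4-one | CC(C)(C)[Si](C)(C)OC[C@@]1(C)CC(=O)c2cc(C(C)=O)c(O)cc2O1
A6 | alternative 3 | 4,6-diacetylresorcinol | CC(=O)c1cc(C(C)=O)c(O)cc1O
A7 | alternative 3 | 1-[(tert-butyldimethylsilyl)oxy]propan-2-one | CC(=O)CO[Si](C)(C)C(C)(C)C
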